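The isoflavone is cut on both sides of the C4 carbonyl, which lies between C4a of ring A and C3 of ring C. Since C3 is the nucleophilic β-carbon of the O1–C2=C3 enol ether, C4 can be supplied as carbon monoxide. One carbonylative Heck coupling joins a ring A aryl iodide, CO and a ring B β-methoxystyrene, making C4a–C4 and C4–C3 and leaving an open-chain methoxy enone. The iodide carries a methoxymethyl ether on the future O1 and benzyl ethers on the C5 and C7 oxygens, so only one oxygen can close ring C. Acid then forms the pyranone and hydrogenolysis frees the phenols.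

Key step: step 9

Remark on the iodide: in compound 8 the iodine sits between the methoxymethoxy group and one benzyloxy group, so its correct locants are 1,3-bis(benzyloxy)-4-iodo-2-methoxy-5-(methoxymethoxy).

Assumption: the Wittig reaction of step 8 is taken to give an E/Z mixture from which the E isomer 14 is separated by chromatography, and only this isomer is carried on.

Step 1
Reactants: 1 methyl 3,5-dihydroxy-4-methoxybenzoate
Product: 2 methyl 3,5-bis(benzyloxy)-4-methoxybenzoate
Conditions: BnBr (2.4 equiv), K2CO3, DMF, 60 °C
Reagents that add atoms: benzyl bromide, BrCc1ccccc1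
Why: Williamson ether synthesis, in which carbonate deprotonates both phenols and the benzylic bromide alkylates them while the ester and the flanked methoxy group stay untouched.

Step 2
Reactants: 2 methyl 3,5-bis(benzyloxy)-4-methoxybenzoate
Product: 3 [3,5-bis(benzyloxy)-4-methoxyphenyl]methanol
Conditions: LiAlH4, THF, 0 °C to rt
Reagents that add atoms: none
Why: Hydride reduction of the ester to the primary benzylic alcohol, to which aryl benzyl and methyl ethers are inert.

Step 3
Reactants: 3 [3,5-bis(benzyloxy)-4-methoxyphenyl]methanol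
Product: 4 3,5-bis(benzyloxy)-4-methoxybenzaldehyde
Conditions: MnO2 (activated, excess), CH2Cl2, rt
Reagents that add atoms: none
Why: Selective oxidation of a benzylic alcohol by MnO2, which stops cleanly at the aldehyde.

Step 4
Reactants: 4 3,5-bis(benzyloxy)-4-methoxybenzaldehyde
Product: 6 3,5-bis(benzyloxy)-4-methoxyphenol, via aryl formate 5 (not isolated)
Conditions: mCPBA, CH2Cl2, 0 °C to rt; aq. NaHCO3 wash; then K2CO3 (0.2 equiv), MeOH, rt
Reagents that add atoms: meta-chloroperoxybenzoic acid, OOC(=O)c1cccc(Cl)c1
Why: Baeyer–Villiger oxidation of an electron-rich benzaldehyde, in which the trialkoxyaryl group migrates in the Criegee intermediate to give the aryl formate, followed by mild methanolysis to the phenol.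

Step 5
Reactants: 6 3,5-bis(benzyloxy)-4-methoxyphenol
Product: 7 3,5-bis(benzyloxy)-2-iodo-4-methoxyphenol
Conditions: NIS (1.0 equiv), CH2Cl2, −20 to 0 °C, dark
Reagents that add atoms: N-iodosuccinimide, O=C1CCC(=O)N1I
Why: Electrophilic aromatic iodination ortho to the phenol, where the two ortho positions are equivalent by symmetry and the para position is blocked by the methoxy group, so one equivalent of NIS should give a single mono-iodide.

Step 6
Reactants: 7 3,5-bis(benzyloxy)-2-iodo-4-methoxyphenol
Product: 8 1,3-bis(benzyloxy)-4-iodo-2-methoxy-5-(methoxymethoxy)benzene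
Conditions: MOMCl, i-Pr2NEt, CH2Cl2, 0 °C to rt
Reagents that add atoms: chloromethyl methyl ether, COCCl
Why: O-alkylation of the phenol to its methoxymethyl acetal, the only acid-labile ether in the molecule, which marks this oxygen as the future O1.

Step 7
Reactants: 9 1,2,3,4-tetramethoxybenzene
Product: 11 2,3,4,5-tetramethoxybenzaldehyde, via α-chloro ether 10 (not isolated)
Conditions: Cl2CHOMe, TiCl4, CH2Cl2, −10 to 0 °C; then ice-water
Reagents that add atoms: dichloromethyl methyl ether, COC(Cl)Cl; water, O
Why: Rieche formylation, in which the chloro(methoxy)carbenium ion generated by TiCl4 attacks one of the two equivalent free ring positions and aqueous work-up hydrolyses the α-chloro ether to the aldehyde.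

Step 8
Reactants: 11 2,3,4,5-tetramethoxybenzaldehyde; 12 (methoxymethyl)triphenylphosphonium chloride
Product: 14 1,2,3,4-tetramethoxy-5-[(E)-2-methoxyethenyl]benzene, via phosphorus ylide 13 (not isolated)
Conditions: KOt-Bu, THF, 0 °C; then 11, 0 °C to rt; chromatography on Et3N-washed silica
Reagents that add atoms: none
Why: Wittig olefination, in which KOt-Bu converts 12 into ylide 13 and this methoxymethylenates the aldehyde; an E/Z mixture is expected, from which the E isomer is taken by chromatography.

Step 9
Reactants: 8 1,3-bis(benzyloxy)-4-iodo-2-methoxy-5-(methoxymethoxy)benzene; 14 1,2,3,4-tetramethoxy-5-[(E)-2-methoxyethenyl]benzene; 15 carbon monoxide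
Product: 16 (E)-1-[2,4-bis(benzyloxy)-3-methoxy-6-(methoxymethoxy)phenyl]-3-methoxy-2-(2,3,4,5-tetramethoxyphenyl)prop-2-en-1-one
Conditions: Pd(OAc)2 (10 mol %), P(t-Bu)3·HBF4 (20 mol %), Cy2NMe (3 equiv), 14 (2.5 equiv), CO (10 bar), 1,4-dioxane (anhydrous), 100 °C
Reagents that add atoms: none
Why: Proposed new method: zerovalent palladium, formed in the flask from Pd(OAc)2, the phosphine and CO, inserts into the C–I bond of 8; the di-ortho-alkoxy arylpalladium iodide (divalent palladium) should take up CO quickly because insertion relieves crowding at the metal, and CO pressure keeps the aroyl complex from reverting. The monophosphine aroylpalladium iodide is an acyl electrophile: it binds enol ether 14 and delivers the aroyl group to the aryl-bearing carbon, the site made nucleophilic by the methoxy oxygen, while palladium goes to the oxygen-bearing carbon; syn β-hydride elimination of the remaining, doubly activated hydrogen and capture of HI by Cy2NMe release enone 16 and regenerate the catalyst. The closest known reaction types are the carbonylative Heck coupling of aryl halides or triflates with terminal vinyl ethers to 3-alkoxy enones and the palladium-catalysed aroylation of vinyl ethers with aroyl chlorides; neither has been shown with a 1,2-disubstituted β-aryl enol ether or with so hindered an aryl iodide. No ring closes and no stereocentre forms; syn addition followed by syn elimination from the E enol ether should give the E enone, and its geometry is erased in step 10 in any case. Two selectivities are needed: CO insertion must precede alkene insertion, which the CO pressure and the two ortho substituents (slow direct arylation of an internal alkene) should secure, and the acyl group must bond to the carbon remote from oxygen, which the polarity of the enol ether, reinforced by electron-rich ring B, should secure. The methoxymethyl and benzyl ethers are inert to the amine base and to palladium in the absence of hydrogen, and anhydrous, alcohol-free conditions prevent diversion of the aroyl complex to acid or ester.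

Step 10
Reactants: 16 (E)-1-[2,4-bis(benzyloxy)-3-methoxy-6-(methoxymethoxy)phenyl]-3-methoxy-2-(2,3,4,5-tetramethoxyphenyl)prop-2-en-1-one
Product: 18 5,7-bis(benzyloxy)-6-methoxy-3-(2,3,4,5-tetramethoxyphenyl)-4H-chromen-4-one, via free phenol 17 (not isolated)
Conditions: HCl (1.25 M in MeOH), THF, 50 °C
Reagents that add atoms: none
Why: Acid-catalysed acetal cleavage frees the C8a phenol, which adds to the β-carbon of the methoxy enone (C2) and expels methanol in a conjugate addition–elimination (6-endo closure) that is driven by formation of the aromatic pyranone; benzyl and methyl ethers are stable to HCl in methanol.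

Step 11
Reactants: 18 5,7-bis(benzyloxy)-6-methoxy-3-(2,3,4,5-tetramethoxyphenyl)-4H-chromen-4-one
Product: 19 irisjaponin A, 5,7-dihydroxy-6-methoxy-3-(2,3,4,5-tetramethoxyphenyl)-4H-chromen-4-one
Conditions: H2 (1 atm), Pd/C (10 wt %), EtOAc–MeOH, rt, stopped at consumption of 18
Reagents that add atoms: none
Why: Hydrogenolysis of the two aryl benzyl ethers over Pd/C frees the C5 and C7 hydroxyls, while methyl ethers are inert and ambient pressure with close monitoring should spare the C2=C3 bond.

Compound list
1 | methyl 3,5-dihydroxy-4-methoxybenzoate | COC(=O)c1cc(O)c(OC)c(O)c1 | starting material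
2 | methyl 3,5-bis(benzyloxy)-4-methoxybenzoate | COC(=O)c1cc(OCc2ccccc2)c(OC)c(OCc2ccccc2)c1 | intermediate
3 | [3,5-bis(benzyloxy)-4-methoxyphenyl]methanol | OCc1cc(OCc2ccccc2)c(OC)c(OCc2ccccc2)c1 | intermediate
4 | 3,5-bis(benzyloxy)-4-methoxybenzaldehyde | O=Cc1cc(OCc2ccccc2)c(OC)c(OCc2ccccc2)c1 | intermediate
5 | 3,5-bis(benzyloxy)-4-methoxyphenyl formate | O=COc1cc(OCc2ccccc2)c(OC)c(OCc2ccccc2)c1 | intermediate (not isolated)
6 | 3,5-bis(benzyloxy)-4-methoxyphenol | Oc1cc(OCc2ccccc2)c(OC)c(OCc2ccccc2)c1 | intermediate
7 | 3,5-bis(benzyloxy)-2-iodo-4-methoxyphenol | Oc1cc(OCc2ccccc2)c(OC)c(OCc2ccccc2)c1I | intermediate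
8 | 1,3-bis(benzyloxy)-4-iodo-2-methoxy-5-(methoxymethoxy)benzene | COCOc1cc(OCc2ccccc2)c(OC)c(OCc2ccccc2)c1I | intermediate
9 | 1,2,3,4-tetramethoxybenzene | COc1ccc(OC)c(OC)c1OC | starting material
10 | 1-[chloro(methoxy)methyl]-2,3,4,5-tetramethoxybenzene (racemic) | COC(Cl)c1cc(OC)c(OC)c(OC)c1OC | intermediate (not isolated)
11 | 2,3,4,5-tetramethoxybenzaldehyde | COc1cc(C=O)c(OC)c(OC)c1OC | intermediate
12 | (methoxymethyl)triphenylphosphonium chloride | COC[P+](c1ccccc1)(c1ccccc1)c1ccccc1.[Cl-] | starting material
13 | (methoxymethylidene)triphenyl-λ5-phosphane | COC=P(c1ccccc1)(c1ccccc1)c1ccccc1 | intermediate (not isolated)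
14 | 1,2,3,4-tetramethoxy-5-[(E)-2-methoxyethenyl]benzene | CO/C=C/c1cc(OC)c(OC)c(OC)c1OC | intermediate
15 | carbon monoxide | [C-]#[O+] | starting material
16 | (E)-1-[2,4-bis(benzyloxy)-3-methoxy-6-(methoxymethoxy)phenyl]-3-methoxy-2-(2,3,4,5-tetramethoxyphenyl)prop-2-en-1-one | CO/C=C(\c1cc(OC)c(OC)c(OC)c1OC)C(=O)c1c(OCOC)cc(OCc2ccccc2)c(OC)c1OCc1ccccc1 | intermediate
17 | (E)-1-[2,4-bis(benzyloxy)-6-hydroxy-3-methoxyphenyl]-3-methoxy-2-(2,3,4,5-tetramethoxyphenyl)prop-2-en-1-one | CO/C=C(\c1cc(OC)c(OC)c(OC)c1OC)C(=O)c1c(O)cc(OCc2ccccc2)c(OC)c1OCc1ccccc1 | intermediate (not isolated)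
18 | 5,7-bis(benzyloxy)-6-methoxy-3-(2,3,4,5-tetramethoxyphenyl)-4H-chromen-4-one | COc1cc(-c2coc3cc(OCc4ccccc4)c(OC)c(OCc4ccccc4)c3c2=O)c(OC)c(OC)c1OC | intermediate
19 | irisjaponin A, 5,7-dihydroxy-6-methoxy-3-(2,3,4,5-tetramethoxyphenyl)-4H-chromen-4-one | COc1cc(-c2coc3cc(O)c(OC)c(O)c3c2=O)c(OC)c(OC)c1OC | target

Total step count: 11 steps.
Longest linear sequence: 9 steps (steps 1 to 6, then 9, 10 and 11); the ring B branch is steps 7 and 8.

Steps most likely to fail

1. Step 9 (carbonylative Heck coupling). The hindered aroylpalladium intermediate may not engage the internal enol ether fast enough, so that reduction of the iodide, direct non-carbonylative coupling or capture of the acyl group by adventitious nucleophiles takes over; acyl transfer to the wrong alkene carbon is a second failure mode. The fallback is the deoxybenzoin route, all of it known chemistry; it sets out from iodide 8 and enol ether 14 and comes back at isoflavone 18. Enol ether 14 is hydrolysed (aq. HCl, THF, rt) to (2,3,4,5-tetramethoxyphenyl)acetaldehyde F1. Iodide 8 undergoes iodine–magnesium exchange (i-PrMgCl·LiCl, THF, −20 °C) to [2,4-bis(benzyloxy)-3-methoxy-6-(methoxymethoxy)phenyl]magnesium chloride F2, which is added to F1 (LaCl3·2LiCl to suppress enolisation, −78 to 0 °C) to give racemic 1-[2,4-bis(benzyloxy)-3-methoxy-6-(methoxymethoxy)phenyl]-2-(2,3,4,5-tetramethoxyphenyl)ethan-1-ol F3. Dess–Martin oxidation should give the deoxybenzoin 1-[2,4-bis(benzyloxy)-3-methoxy-6-(methoxymethoxy)phenyl]-2-(2,3,4,5-tetramethoxyphenyl)ethan-1-one F4. Condensation with N,N-dimethylformamide dimethyl acetal (toluene, 90 °C) should give the enaminone (E)-1-[2,4-bis(benzyloxy)-3-methoxy-6-(methoxymethoxy)phenyl]-3-(dimethylamino)-2-(2,3,4,5-tetramethoxyphenyl)prop-2-en-1-one F5. The acid conditions of step 10 then remove the methoxymethyl group and close ring C with loss of dimethylamine to give 18.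

2. Step 8 (Wittig methoxymethylenation). Geometric control in the olefination may be poor, and material may be lost on separating the isomers or by hydrolysis of the enol ether on silica. The fallback builds the E geometry stereoselectively; it sets out from aldehyde 11 and comes back at enol ether 14. Takai olefination (CHI3, CrCl2, THF, 0 °C) should give 1-[(E)-2-iodoethenyl]-2,3,4,5-tetramethoxybenzene F6 with high E selectivity. A copper-catalysed C–O coupling with methanol (CuI, 3,4,7,8-tetramethyl-1,10-phenanthroline, Cs2CO3, toluene, 80 °C) then replaces iodine by methoxy with retention of the double-bond geometry.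

3. Step 11 (debenzylation). Hydrogen may over-reduce the C2=C3 bond of the pyranone ring, or cleavage of the hindered C5 benzyl ether may stall. The fallback replaces hydrogenolysis by Lewis-acid cleavage with a cation scavenger (BCl3, pentamethylbenzene, CH2Cl2, −78 °C), so that no hydrogen is present; it sets out from 18 and comes back at target 19 without any new compound, and at this temperature the methyl ethers should survive.

Further compounds
F1 | step 9 | (2,3,4,5-tetramethoxyphenyl)acetaldehyde | COc1cc(CC=O)c(OC)c(OC)c1OC
F2 | step 9 | [2,4-bis(benzyloxy)-3-methoxy-6-(methoxymethoxy)phenyl]magnesium chloride | COCOc1cc(OCc2ccccc2)c(OC)c(OCc2ccccc2)c1[Mg]Cl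
F3 | step 9 | 1-[2,4-bis(benzyloxy)-3-methoxy-6-(methoxymethoxy)phenyl]-2-(2,3,4,5-tetramethoxyphenyl)ethan-1-ol (racemic) | COCOc1cc(OCc2ccccc2)c(OC)c(OCc2ccccc2)c1C(O)Cc1cc(OC)c(OC)c(OC)c1OC
F4 | step 9 | 1-[2,4-bis(benzyloxy)-3-methoxy-6-(methoxymethoxy)phenyl]-2-(2,3,4,5-tetramethoxyphenyl)ethan-1-one | COCOc1cc(OCc2ccccc2)c(OC)c(OCc2ccccc2)c1C(=O)Cc1cc(OC)c(OC)c(OC)c1OC
F5 | step 9 | (E)-1-[2,4-bis(benzyloxy)-3-methoxy-6-(methoxymethoxy)phenyl]-3-(dimethylamino)-2-(2,3,4,5-tetramethoxyphenyl)prop-2-en-1-one | CN(C)/C=C(\c1cc(OC)c(OC)c(OC)c1OC)C(=O)c1c(OCOC)cc(OCc2ccccc2)c(OC)c1OCc1ccccc1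
F6 | step 8 | 1-[(E)-2-iodoethenyl]-2,3,4,5-tetramethoxybenzene | COc1cc(/C=C/I)c(OC)c(OC)c1OC
F0 | step 11 | none | none
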